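**Retrosynthetic overview**
1. The C5 carbinol is the only stereocentre. It is set last, from the C5 ketone of the bicyclic 4,5-dione, by enantioselective transfer hydrogenation.
2. Key disconnection: the O1–C2 carbon–oxygen bond of the 4-pyrone. It is made by cyclodehydration of an open 2-(3-oxoacyl)cyclohexane-1,3-dione.
3. That tetraketone comes from C-acylation of cyclohexane-1,3-dione (C4–C4a) by an acylketene. The acylketene is released from a tert-butyl β-keto ester in the same flask as the ring closure.
4. The β-keto ester comes from a C18 pheromone aldehyde, which already holds the Z-alkene, and a diazoacetate.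
5. Ring order: ring B (carbocycle) is bought with the dione. Ring A (pyrone) is the only ring formed, in step 2.

Assumption: (Z)-octadec-13-enal, a moth pheromone active made on scale (Z at least 95%), and tert-butyl diazoacetate are bought. Chromene numbering (O1, C2 to C8a) is used. The target is the (5S) enantiomer.

Step 1
Reactants: 1 (Z)-octadec-13-enal; 2 tert-butyl diazoacetate
Product: 3 tert-butyl (Z)-3-oxoicos-15-enoate
Conditions: 2 (1.15 equiv), SnCl2 (10 mol%), CH2Cl2, 23 °C, 3 h
Reagents that add atoms: none
Why: Roskamp reaction, in which SnCl2 activates the aldehyde, the diazo carbon adds to C=O and a 1,2-hydride shift with loss of N2 gives the β-keto ester directly; aliphatic aldehydes are the best substrates, no metal carbene forms so the Z-alkene is untouched, and no stereocentre is created.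

Step 2
Reactants: 3 tert-butyl (Z)-3-oxoicos-15-enoate; 4 cyclohexane-1,3-dione
Product: 7 2-[(Z)-heptadec-12-en-1-yl]-7,8-dihydro-4H-chromene-4,5(6H)-dione, via acylketene 5 (not isolated), via tetraketone 6 (not isolated)
Conditions: 3 added over 1 h to 4 (1.5 equiv), xylenes, 135 °C, Dean–Stark trap with 4 Å MS, 2 h; then p-TsOH·H2O (5 mol%), 110 °C, 30 min
Reagents that add atoms: none
Why: Thermal loss of tert-butanol from the tert-butyl β-keto ester gives the acylketene (transacetoacetylation chemistry), which acylates the enol carbon of 4 because O-acylation is reversible at this temperature, and acid-catalysed cyclodehydration then joins the ring enol oxygen to the side-chain ketone carbon (O1–C2, the classical 4-pyrone and chromone closure of 1,3,5-tricarbonyls, as seen with diketene and cyclic 1,3-dicarbonyl enols); no stereocentre is formed and the Z-alkene tolerates brief catalytic acid.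

Step 3
Reactants: 7 2-[(Z)-heptadec-12-en-1-yl]-7,8-dihydro-4H-chromene-4,5(6H)-dione
Product: 8 (5S)-2-[(Z)-heptadec-12-en-1-yl]-5-hydroxy-5,6,7,8-tetrahydro-4H-chromen-4-one
Conditions: RuCl[(S,S)-TsDPEN](p-cymene) (2 mol%), HCO2H/Et3N (5:2, 5 equiv HCO2H), CH2Cl2, 25 °C, 16 h
Reagents that add atoms: none
Why: Proposed new method: site- and enantioselective Noyori–Ikariya asymmetric transfer hydrogenation of the ring B ketone of a 3-acyl-4-pyrone (a 7,8-dihydrochromene-4,5-dione), a substrate class on which this reaction has not been shown; the 18-electron Ru–H/N–H species formed from formate passes H− and H+ through an outer-sphere six-membered transition state to C5=O only, because C4=O is deactivated as a doubly vinylogous ester with pyrylium-olate character, the conjugate positions C2 and C8a are fully substituted, and the isolated Z-alkene offers no polar handle; the flat pyrone takes the place held by the arene of 1-tetralone under the p-cymene ligand (C–H/π and C–H/lone-pair attraction), so the (S,S)-catalyst delivers hydride to the Re face and sets (5S), loss of CO2 makes the step irreversible, and the O–H···O=C4 hydrogen bond stabilises the product; closest known reaction type: asymmetric transfer hydrogenation of 1-tetralones and chroman-4-ones, where (S,S)-TsDPEN gives the (S)-alcohols.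

**Compound list**
1 | (Z)-octadec-13-enal | CCCC/C=C\CCCCCCCCCCCC=O | starting material
2 | tert-butyl diazoacetate | CC(C)(C)OC(=O)C=[N+]=[N-] | starting material
3 | tert-butyl (Z)-3-oxoicos-15-enoate | CCCC/C=C\CCCCCCCCCCCC(=O)CC(=O)OC(C)(C)C | intermediate
4 | cyclohexane-1,3-dione | O=C1CCCC(=O)C1 | starting material
5 | (15Z)-icosa-1,15-diene-1,3-dione (acylketene, not isolated) | CCCC/C=C\CCCCCCCCCCCC(=O)C=C=O | intermediate
6 | 2-[(Z)-3-oxoicos-15-enoyl]cyclohexane-1,3-dione (tetraketone, drawn in the keto form, not isolated) | CCCC/C=C\CCCCCCCCCCCC(=O)CC(=O)C1C(=O)CCCC1=O | intermediate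
7 | 2-[(Z)-heptadec-12-en-1-yl]-7,8-dihydro-4H-chromene-4,5(6H)-dione | CCCC/C=C\CCCCCCCCCCCc1cc(=O)c2c(o1)CCCC2=O | intermediate
8 | (5S)-2-[(Z)-heptadec-12-en-1-yl]-5-hydroxy-5,6,7,8-tetrahydro-4H-chromen-4-one | CCCC/C=C\CCCCCCCCCCCc1cc(=O)c2c(o1)CCC[C@@H]2O | target

**Totals:** 3 steps. The longest linear sequence is 3 (1 to 3 to 7 to 8).

**Steps most likely to fail**

**Step 3 (the proposed new step).**
- Risks: hydride may go to C8a or C2 in a conjugate sense. Turnover may be slow on a ketone that is partly a vinylogous ester. The peri C4 carbonyl may lower the ee. The acidic medium may ionise the C5 alcohol.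
- Fallback: known chemistry, resolution in place of asymmetric catalysis. It sets out from 7.
- Luche reduction (NaBH4, CeCl3·7H2O, MeOH/THF, −40 °C) gives racemic 2-[(Z)-heptadec-12-en-1-yl]-5-hydroxy-5,6,7,8-tetrahydro-4H-chromen-4-one F1.
- Kinetic resolution follows with immobilised lipase B from Candida antarctica and vinyl acetate in MTBE at 30 °C, taken to about 52% conversion.
- By the Kazlauskas rule, as for 1-tetralol, the (R)-enantiomer is acetylated to (5R)-2-[(Z)-heptadec-12-en-1-yl]-4-oxo-5,6,7,8-tetrahydro-4H-chromen-5-yl acetate F2, which is removed by chromatography.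
- The unreacted (S)-alcohol is 8, where the fallback comes back to the route.

**Step 2.**
- Risks: the enol of 4 may stay acylated on oxygen. The water from ring closure may hydrolyse 5, and decarboxylation would follow. A Pechmann-type closure may give the isomeric 2-pyranone.
- Fallback: the pyrone oxygen–carbon bond is closed on an alkyne instead of a ketone. It sets out from 1 and uses 4 again.
- Ohira–Bestmann homologation (dimethyl (1-diazo-2-oxopropyl)phosphonate, K2CO3, MeOH, 23 °C) gives (Z)-nonadec-14-en-1-yne F3.
- n-BuLi in THF at −78 °C, then CO2 and an HCl work-up, gives (Z)-icos-15-en-2-ynoic acid F4.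
- DCC, DMAP and Et3N in CH2Cl2 with 4 give first the enol ester 3-oxocyclohex-1-en-1-yl (Z)-icos-15-en-2-ynoate F5.
- A DMAP-mediated O-to-C acyl shift in the same flask then gives 3-hydroxy-2-[(Z)-icos-15-en-2-ynoyl]cyclohex-2-en-1-one F6.
- F6 closes by 6-endo-dig oxa-Michael addition (Et3N, or AgOTf 5 mol%) to 7, where the fallback comes back to the route.

**Step 1.**
- Risks: aged aldehyde (peracid, trimer), aldol self-condensation on SnCl2, and the handling limits of the diazo ester on scale.
- Fallback: aldol addition followed by oxidation in place of the diazo insertion. It sets out from 1.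
- The lithium enolate of tert-butyl acetate (LiN(iPr)2, THF, −78 °C) adds to 1 to give racemic tert-butyl (Z)-3-hydroxyicos-15-enoate F7.
- Dess–Martin periodinane (NaHCO3, CH2Cl2, 23 °C) erases that carbinol centre and gives 3, where the fallback comes back to the route.

**Further compounds**
F1 | step 3 | racemic 2-[(Z)-heptadec-12-en-1-yl]-5-hydroxy-5,6,7,8-tetrahydro-4H-chromen-4-one | CCCC/C=C\CCCCCCCCCCCc1cc(=O)c2c(o1)CCCC2O
F2 | step 3 | (5R)-2-[(Z)-heptadec-12-en-1-yl]-4-oxo-5,6,7,8-tetrahydro-4H-chromen-5-yl acetate | CCCC/C=C\CCCCCCCCCCCc1cc(=O)c2c(o1)CCC[C@H]2OC(C)=O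
F3 | step 2 | (Z)-nonadec-14-en-1-yne | CCCC/C=C\CCCCCCCCCCCC#C
F4 | step 2 | (Z)-icos-15-en-2-ynoic acid | CCCC/C=C\CCCCCCCCCCCC#CC(=O)O
F5 | step 2 | 3-oxocyclohex-1-en-1-yl (Z)-icos-15-en-2-ynoate | CCCC/C=C\CCCCCCCCCCCC#CC(=O)OC1=CC(=O)CCC1
F6 | step 2 | 3-hydroxy-2-[(Z)-icos-15-en-2-ynoyl]cyclohex-2-en-1-one | CCCC/C=C\CCCCCCCCCCCC#CC(=O)C1=C(O)CCCC1=O
F7 | step 1 | racemic tert-butyl (Z)-3-hydroxyicos-15-enoate | CCCC/C=C\CCCCCCCCCCCC(O)CC(=O)OC(C)(C)C
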